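**Retrosynthetic overview**
- The stearate is cut last at the acyl C–O bond. This leaves the C7 benzylic alcohol, which comes from the C7 aldehyde; the carbon stays at the aldehyde level until the phenol oxygen is tied into the ring, because a free para-hydroxybenzyl ester would ionise.
- Ring B (the oxepine) is opened at C3–C4 and O1–C2. The strategy rests on the segment O1–C2H2–C3(=CH2)–C4H of ring B, which is a single propadiene unit lying between the phenol oxygen and the terminal vinyl carbon (C4) of an ortho-vinylphenol.
- The vinylphenol, 4-hydroxy-3-vinylbenzaldehyde, comes from 3-bromo-4-hydroxybenzaldehyde by one Suzuki vinylation.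
- Ring order: ring A (the benzene ring) is bought; ring B (seven-membered) is the only ring formed, in step 2.

Key step: step 2

Remark: the target has no stereocentre; its only stereochemical element, the cis C4=C5 alkene, is fixed by ring B. Propadiene is assumed to be condensed into a pressure tube and run under argon, so that no allene/oxygen mixture forms.

**Step 1**
Reactants: 1 3-bromo-4-hydroxybenzaldehyde; 2 potassium vinyltrifluoroborate
Product: 3 4-hydroxy-3-vinylbenzaldehyde
Conditions: PdCl2(dppf) (3 mol%), K2CO3 (3 equiv), 1,4-dioxane/H2O 4:1, 85 °C; aq. NH4Cl work-up, BHT added before concentration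
Reagents that add atoms: potassium vinyltrifluoroborate, C=C[B-](F)(F)F.[K+]
Why: Suzuki-Miyaura coupling, in which the para-formyl group keeps the C–Br bond reactive toward oxidative addition even in the phenoxide form and the trifluoroborate releases the vinylboron species slowly, which should limit Heck-type side reactions.

**Step 2**
Reactants: 3 4-hydroxy-3-vinylbenzaldehyde; 4 propadiene
Product: 5 3-methylene-2,3-dihydro-1-benzoxepine-7-carbaldehyde
Conditions: Pd(OAc)2 (10 mol%), anhydrous Cu(OAc)2 (2.2 equiv), propadiene (3–4 equiv, condensed in), MeCN, sealed tube, argon, 70 °C
Reagents that add atoms: propadiene, C=C=C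
Why: Mechanism: the acidic phenol of 3 binds divalent palladium as the phenoxide and acetate-assisted concerted metalation-deprotonation of the terminal vinyl C–H cis to ring A gives a six-membered oxapalladacycle (O1, C9a, C5a, C5, C4, Pd); propadiene then inserts into the Pd–C4 bond through its central carbon, which forms C3–C4 and gives a pi-allyl palladium phenoxide, and C–O reductive elimination at an allyl CH2 terminus forms O1–C2 before Cu(OAc)2 returns zerovalent palladium to divalent palladium. The closest known reaction type is the oxidative (5+2) annulation of ortho-alkenylphenols with allenes under Pd(OAc)2 and Cu(OAc)2 to 3-alkylidene-2,3-dihydro-1-benzoxepines, of which propadiene is the unsubstituted member of the allene class. Ring B, the only ring formed, closes as a seven-membered ring by reductive elimination from the eight-membered sigma-allyl form of the palladacycle, so the closure is a ring contraction with loss of the metal. No stereocentre is formed; the cis C4=C5 geometry follows from the fact that only the vinyl hydrogen cis to the arene is within reach of the phenoxide-bound metal. The step needs seven-ring closure to win over chromene formation and one sense of C–O bond formation: propadiene carries no allylic hydrogen, so the beta-hydride elimination that opens the chromene pathway has nothing to remove, and its two CH2 termini are identical. The para-formyl group is inert to both metals, makes the phenol acidic enough for easy palladium phenoxide formation and keeps the benzylic carbon at the aldehyde level, where no para-quinone methide can form.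

**Step 3**
Reactants: 5 3-methylene-2,3-dihydro-1-benzoxepine-7-carbaldehyde
Product: 6 (3-methylene-2,3-dihydro-1-benzoxepin-7-yl)methanol
Conditions: NaBH4 (1 equiv), MeOH/THF 1:1, 0 °C; aq. NH4Cl work-up
Reagents that add atoms: none
Why: 1,2-Hydride reduction of an aryl aldehyde by NaBH4 is fast at 0 °C and should leave the exocyclic methylene, the C4=C5 alkene and the allyl aryl ether untouched.

**Step 4**
Reactants: 6 (3-methylene-2,3-dihydro-1-benzoxepin-7-yl)methanol; 7 stearoyl chloride
Product: 8 (3-methylene-2,3-dihydro-1-benzoxepin-7-yl)methyl octadecanoate
Conditions: stearoyl chloride (1.1 equiv), pyridine (2 equiv), DMAP (5 mol%), CH2Cl2, 0 °C to rt; water wash, chromatography on Et3N-deactivated silica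
Reagents that add atoms: stearoyl chloride, O=C(Cl)CCCCCCCCCCCCCCCCC
Why: DMAP-assisted nucleophilic acyl substitution of a primary alcohol with an acid chloride, in which pyridine takes up the HCl so that the acid-sensitive para-alkoxybenzylic ester and the cross-conjugated triene are not exposed to acid.

**Compound list**
1 | 3-bromo-4-hydroxybenzaldehyde | O=Cc1ccc(O)c(Br)c1 | starting material
2 | potassium vinyltrifluoroborate | C=C[B-](F)(F)F.[K+] | starting material
3 | 4-hydroxy-3-vinylbenzaldehyde | C=Cc1cc(C=O)ccc1O | intermediate
4 | propadiene (allene) | C=C=C | starting material
5 | 3-methylene-2,3-dihydro-1-benzoxepine-7-carbaldehyde | C=C1C=Cc2cc(C=O)ccc2OC1 | intermediate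
6 | (3-methylene-2,3-dihydro-1-benzoxepin-7-yl)methanol | C=C1C=Cc2cc(CO)ccc2OC1 | intermediate
7 | stearoyl chloride (octadecanoyl chloride) | O=C(Cl)CCCCCCCCCCCCCCCCC | starting material
8 | (3-methylene-2,3-dihydro-1-benzoxepin-7-yl)methyl octadecanoate | C=C1C=Cc2cc(COC(=O)CCCCCCCCCCCCCCCCC)ccc2OC1 | target

Total step count: 4. Longest linear sequence: 4 steps (1 → 3 → 5 → 6 → 8).

**Steps most likely to fail**

Step 2. Oligomerisation of propadiene on palladium may outrun its insertion into the palladacycle. Metalation of the unsubstituted vinyl C–H may also be slow enough that oxidative side reactions of the vinylphenol (Wacker-type closure, polymerisation) take over. The fallback sets out from 3 and returns at 5, closing ring B by ring-closing metathesis instead. Phenol 3 would be O-alkylated with 2-(bromomethyl)buta-1,3-diene (C=CC(=C)CBr; K2CO3, DMF, rt; Williamson ether synthesis) to give 4-[(2-methylidenebut-3-en-1-yl)oxy]-3-vinylbenzaldehyde F1. F1 would then be cyclised at high dilution with the first-generation Grubbs catalyst RuCl2(PCy3)2(=CHPh) in CH2Cl2 at 40 °C. The styrene and the monosubstituted vinyl group of the diene should join as C4=C5 with loss of ethene to give 5. The first-generation catalyst is chosen because it engages 1,1-disubstituted alkenes poorly, which should hold back six-ring closure onto the C3 methylidene.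

Step 1. Oxidative addition into the phenoxide form of 1 may be slow, the vinylboron reagent may be lost by protodeboronation, and the free vinylphenol may oligomerise under hot basic conditions. The fallback sets out from 1 and returns at 3, masking the phenol and coupling under neutral conditions. Compound 1 would be silylated (TBSCl, imidazole, DMF, rt) to 3-bromo-4-(tert-butyldimethylsilyloxy)benzaldehyde F2. Stille coupling of F2 with tributyl(vinyl)stannane (Pd(PPh3)4, toluene, 100 °C) would give 4-(tert-butyldimethylsilyloxy)-3-vinylbenzaldehyde F3. The silyl ether would then be cleaved with Bu4NF buffered with AcOH in THF at 0 °C, so that 3 is released only under cold, nearly neutral conditions.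

Step 4. HCl from the acid chloride may ionise the electron-rich benzylic C–O bond during acylation or on silica, and acid may shift the exocyclic alkene. The fallback sets out from 6 and returns at 8, activating the alcohol instead of the acid. It is a Mitsunobu esterification of 6 with stearic acid (O=C(O)CCCCCCCCCCCCCCCCC), PPh3 and diisopropyl azodicarboxylate in THF at 0 °C to rt. The carboxylate displaces the oxyphosphonium at the primary benzylic carbon, and no acid chloride or HCl is present. This way makes no new compound (F0).

**Further compounds**
F1 | step 2 | 4-[(2-methylidenebut-3-en-1-yl)oxy]-3-vinylbenzaldehyde | C=CC(=C)COc1ccc(C=O)cc1C=C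
F2 | step 1 | 3-bromo-4-(tert-butyldimethylsilyloxy)benzaldehyde | CC(C)(C)[Si](C)(C)Oc1ccc(C=O)cc1Br
F3 | step 1 | 4-(tert-butyldimethylsilyloxy)-3-vinylbenzaldehyde | CC(C)(C)[Si](C)(C)Oc1ccc(C=O)cc1C=C
F0 | step 4 | none | none
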